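**Plan**
Numbering: C1 carries the aryl group, C2 the hydroxymethyl group, C3 the formyl group, C4 is the vinylic CH, and C4a/C8a are the fusion carbons.
Retrosynthesis: the C3–CHO bond and the C3=C4 unsaturation go back to a C4 ketone; the tetralone is cut at C1–C8a, the resulting 1,2-diarylcyclobutanol at C4–C4a, and the cyclobutanone at C1–C2 and C3–C4 ([2+2]).
Forward: the four-membered ring is made first (keteniminium ion plus allyl benzyl ether), the second aryl group is added to its carbonyl, oxidative ring expansion closes the six-membered ring onto ring A, and the enal is installed before global debenzylation.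
Enabling feature: ring A is a 3,5-dimethoxy-4-oxygenated phenyl whose two carbons ortho to C4a are equivalent and methoxy-activated, so a benzylic C1 radical tied to it through C2, C3 and the C4 carbonyl can form C1–C8a in only one regiochemical sense.
Stereochemistry: C2 is set in the [2+2] by a C2-symmetric pyrrolidine auxiliary; C1 is set trans to C2 during ring closure; the two other cyclobutane centres are erased in that step.

Key step: step 6

Assumption: the enantiomer of the trans-2,5-dimethylpyrrolidine amide is chosen to deliver the (3S) cyclobutanone; both hands of the amine are equally available, and the facial sense the cycloaddition shows decides between them.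

**Step 1**
Reactants: 1 4-hydroxy-3,5-dimethoxyphenylacetic acid
Product: 3 2-[4-(benzyloxy)-3,5-dimethoxyphenyl]acetic acid, via benzyl ester 2 (not isolated)
Conditions: BnBr (2.2 equiv), K2CO3, DMF, 60 °C; then aq. NaOH, MeOH, 60 °C; HCl to pH 2
Reagents that add atoms: benzyl bromide, BrCc1ccccc1; sodium hydroxide, [Na+].[OH-]
Why: Williamson O-benzylation of the phenoxide (the carboxylate is benzylated as well) followed by saponification of the benzyl ester should leave only the aryl benzyl ether, which is expected to survive every later step up to the final Lewis-acid cleavage.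

**Step 2**
Reactants: 3 2-[4-(benzyloxy)-3,5-dimethoxyphenyl]acetic acid; 4 trans-2,5-dimethylpyrrolidine (enantiomer giving the (3S) cyclobutanone in step 3)
Product: 6 2-[4-(benzyloxy)-3,5-dimethoxyphenyl]-1-(trans-2,5-dimethylpyrrolidin-1-yl)ethan-1-one, via acid chloride 5 (not isolated)
Conditions: (COCl)2, cat. DMF, CH2Cl2, 0 °C → rt; then 4, Et3N, CH2Cl2, 0 °C → rt
Reagents that add atoms: none
Why: Acid chloride formation followed by N-acylation is the dependable way to acylate a hindered secondary amine, and neither the benzyl ether nor the two stereocentres of the auxiliary are affected.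

**Step 3**
Reactants: 6 2-[4-(benzyloxy)-3,5-dimethoxyphenyl]-1-(trans-2,5-dimethylpyrrolidin-1-yl)ethan-1-one; 7 allyl benzyl ether
Product: 10 (2S,3S)-2-[4-(benzyloxy)-3,5-dimethoxyphenyl]-3-[(benzyloxy)methyl]cyclobutan-1-one, via keteniminium triflate 8 (not isolated), via cyclobutaniminium triflate 9 (not isolated)
Conditions: Tf2O, 2,4,6-collidine, 7 (3 equiv), ClCH2CH2Cl, −20 → 80 °C; then aq. NaHCO3, 60 °C
Reagents that add atoms: water, O
Why: Amide activation with triflic anhydride and α-deprotonation give the keteniminium ion, whose [2+2] cycloaddition with the terminal alkene joins the alkene CH2 to the iminium carbon and the internal carbon to the aryl-bearing carbon (hence the 2-aryl-3-substituted pattern); the C2-symmetric pyrrolidine differentiates the two faces and sets C3, while the enolisable C2 should settle trans to it during hydrolysis of the iminium salt.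

**Step 4**
Reactants: 11 4-bromo-2,6-dimethoxyphenol
Product: 12 2-(benzyloxy)-5-bromo-1,3-dimethoxybenzene
Conditions: BnBr, K2CO3, DMF, 60 °C
Reagents that add atoms: benzyl bromide, BrCc1ccccc1
Why: Williamson etherification of the phenoxide gives the same benzyl protection as on the other aryl ring, so that both phenols can be released together at the end.

**Step 5**
Reactants: 12 2-(benzyloxy)-5-bromo-1,3-dimethoxybenzene; 10 (2S,3S)-2-[4-(benzyloxy)-3,5-dimethoxyphenyl]-3-[(benzyloxy)methyl]cyclobutan-1-one
Product: 14 (1S,2S,3S)-1,2-bis[4-(benzyloxy)-3,5-dimethoxyphenyl]-3-[(benzyloxy)methyl]cyclobutan-1-ol, via aryllithium 13 (not isolated)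
Conditions: 12, n-BuLi, THF, −78 °C; then 10, THF, −78 → −40 °C; H2O quench
Reagents that add atoms: none
Why: Bromine–lithium exchange and 1,2-addition to the strained, highly electrophilic cyclobutanone should outrun enolisation at low temperature; the aryl group is expected to enter anti to the neighbouring C2 aryl group, and a C1 epimer would serve equally well because this carbon becomes the ketone carbon in step 6.

**Step 6**
Reactants: 14 (1S,2S,3S)-1,2-bis[4-(benzyloxy)-3,5-dimethoxyphenyl]-3-[(benzyloxy)methyl]cyclobutan-1-ol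
Product: 15 (3S,4S)-6-(benzyloxy)-4-[4-(benzyloxy)-3,5-dimethoxyphenyl]-3-[(benzyloxy)methyl]-5,7-dimethoxy-3,4-dihydronaphthalen-1(2H)-one
Conditions: AgNO3 (20 mol %), K2S2O8 (2 equiv), CH2Cl2/H2O 1:1, 30 °C
Reagents that add atoms: none
Why: Silver(II) formed from Ag(I) and persulfate (or direct one-electron oxidation of the electron-rich carbinol aryl ring) converts the tertiary cyclobutanol into its alkoxy radical, and relief of ring strain drives β-scission of the ring bond toward the aryl-bearing carbon, unmasking the aryl ketone (future C4) and a 4-alkoxybenzylic radical at the future C1. This radical, or the benzylic cation formed from it by a further one-electron oxidation, attacks the carbon ortho to the new acyl group, and oxidation plus proton loss from the cyclohexadienyl intermediate restores aromaticity; the closest known reaction type is the oxidative ring expansion of 1-arylcyclobutanols to 1-tetralones by alkoxy-radical β-scission and homolytic aromatic substitution. The one ring formed is the six-membered carbocycle C1–C2–C3–C4–C4a–C8a, closed by ortho attack (6-endo with respect to the C4a–C8a aromatic edge; ipso 5-exo attack would give a spiro radical that cannot rearomatise directly). The one new stereocentre, C1, is set under substrate control by C2: the planar benzylic centre should close through a half-chair in which the benzyloxymethyl group is pseudo-equatorial and the aryl group turns away from it, giving the 1,2-trans tetralone, and since the carbinol carbon becomes the carbonyl and the benzylic carbon becomes planar, every cyclobutanol diastereomer converges on this product. The step needs scission toward the benzylic carbon and not toward the ring CH2, which benzylic stabilisation secures, and a single site of arylation, which the two equivalent ortho carbons of the 4-benzyloxy-3,5-dimethoxyphenyl ring (each ortho to one methoxy group and para to the other) secure.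

**Step 7**
Reactants: 15 (3S,4S)-6-(benzyloxy)-4-[4-(benzyloxy)-3,5-dimethoxyphenyl]-3-[(benzyloxy)methyl]-5,7-dimethoxy-3,4-dihydronaphthalen-1(2H)-one
Product: 16 (2Z,3R,4S)-6-(benzyloxy)-4-[4-(benzyloxy)-3,5-dimethoxyphenyl]-3-[(benzyloxy)methyl]-2-(hydroxymethylidene)-5,7-dimethoxy-3,4-dihydronaphthalen-1(2H)-one
Conditions: HCO2Et, NaH, cat. EtOH, THF, 0 °C → rt; 1 M HCl work-up
Reagents that add atoms: ethyl formate, CCOC=O
Why: Crossed Claisen condensation at the only enolisable position (C3 of the target; the other α-carbon is aromatic) is driven by formation of the stabilised β-keto aldehyde enolate, and the C1 and C2 hydrogens are not acidic enough to be disturbed.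

**Step 8**
Reactants: 16 (2Z,3R,4S)-6-(benzyloxy)-4-[4-(benzyloxy)-3,5-dimethoxyphenyl]-3-[(benzyloxy)methyl]-2-(hydroxymethylidene)-5,7-dimethoxy-3,4-dihydronaphthalen-1(2H)-one
Product: 17 (2E,3R,4S)-6-(benzyloxy)-4-[4-(benzyloxy)-3,5-dimethoxyphenyl]-3-[(benzyloxy)methyl]-5,7-dimethoxy-2-[(propan-2-yloxy)methylidene]-3,4-dihydronaphthalen-1(2H)-one
Conditions: 2-iodopropane, K2CO3, acetone, reflux
Reagents that add atoms: 2-iodopropane, CC(C)I
Why: O-alkylation of the hydroxymethylene ketone with a hindered secondary iodide and carbonate should give the vinylogous ester (attack at oxygen is favoured over carbon with such an electrophile), and the double-bond geometry is of no consequence because it is lost in step 9.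

**Step 9**
Reactants: 17 (2E,3R,4S)-6-(benzyloxy)-4-[4-(benzyloxy)-3,5-dimethoxyphenyl]-3-[(benzyloxy)methyl]-5,7-dimethoxy-2-[(propan-2-yloxy)methylidene]-3,4-dihydronaphthalen-1(2H)-one
Product: 19 (1S,2R)-7-(benzyloxy)-1-[4-(benzyloxy)-3,5-dimethoxyphenyl]-2-[(benzyloxy)methyl]-6,8-dimethoxy-1,2-dihydronaphthalene-3-carbaldehyde, via allylic alcohol 18 (not isolated)
Conditions: NaBH4, CeCl3·7H2O, MeOH/THF, −20 → 0 °C; then 1 M HCl, THF, 0 °C → rt
Reagents that add atoms: water, O
Why: Luche 1,2-reduction of the vinylogous ester gives the benzylic allylic alcohol, which in dilute acid should ionise to the oxocarbenium-stabilised C4 cation and be hydrolysed at the former enol-ether carbon with loss of propan-2-ol (Stork–Danheiser-type 1,3-carbonyl transposition), giving the C3=C4 enal without touching C1 or C2, neither of which is enolisable in the product.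

**Step 10**
Reactants: 19 (1S,2R)-7-(benzyloxy)-1-[4-(benzyloxy)-3,5-dimethoxyphenyl]-2-[(benzyloxy)methyl]-6,8-dimethoxy-1,2-dihydronaphthalene-3-carbaldehyde
Product: 20 (1S,2R)-7-hydroxy-1-(4-hydroxy-3,5-dimethoxyphenyl)-2-(hydroxymethyl)-6,8-dimethoxy-1,2-dihydronaphthalene-3-carbaldehyde
Conditions: BCl3, C6HMe5, CH2Cl2, −78 → −40 °C; MeOH quench
Reagents that add atoms: none
Why: Boron trichloride cleaves aryl and alkyl benzyl ethers at low temperature by benzyl-cation transfer to pentamethylbenzene, which keeps the cation away from the electron-rich rings, while the methyl ethers, the enal and both stereocentres should be untouched at this temperature.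

**Compound list**
1 | 4-hydroxy-3,5-dimethoxyphenylacetic acid | COc1cc(CC(=O)O)cc(OC)c1O | starting material
2 | benzyl 2-[4-(benzyloxy)-3,5-dimethoxyphenyl]acetate | COc1cc(CC(=O)OCc2ccccc2)cc(OC)c1OCc1ccccc1 | intermediate
3 | 2-[4-(benzyloxy)-3,5-dimethoxyphenyl]acetic acid | COc1cc(CC(=O)O)cc(OC)c1OCc1ccccc1 | intermediate
4 | trans-2,5-dimethylpyrrolidine (one enantiomer; hand of the auxiliary not drawn here or in 6, 8 and 9) | CC1CCC(C)N1 | starting material
5 | 2-[4-(benzyloxy)-3,5-dimethoxyphenyl]acetyl chloride | COc1cc(CC(=O)Cl)cc(OC)c1OCc1ccccc1 | intermediate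
6 | 2-[4-(benzyloxy)-3,5-dimethoxyphenyl]-1-(trans-2,5-dimethylpyrrolidin-1-yl)ethan-1-one | CC1CCC(C)N1C(=O)Cc1cc(OC)c(OCc2ccccc2)c(OC)c1 | intermediate
7 | allyl benzyl ether | C=CCOCc1ccccc1 | starting material
8 | 1-{2-[4-(benzyloxy)-3,5-dimethoxyphenyl]ethenylidene}-trans-2,5-dimethylpyrrolidin-1-ium triflate (keteniminium salt) | CC1CCC(C)[N+]1=C=Cc1cc(OC)c(OCc2ccccc2)c(OC)c1.[O-]S(=O)(=O)C(F)(F)F | intermediate
9 | 1-{(2S,3S)-2-[4-(benzyloxy)-3,5-dimethoxyphenyl]-3-[(benzyloxy)methyl]cyclobutylidene}-trans-2,5-dimethylpyrrolidin-1-ium triflate | CC1CCC(C)[N+]1=C2C[C@H](COCc3ccccc3)[C@H]2c2cc(OC)c(OCc3ccccc3)c(OC)c2.[O-]S(=O)(=O)C(F)(F)F | intermediate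
10 | (2S,3S)-2-[4-(benzyloxy)-3,5-dimethoxyphenyl]-3-[(benzyloxy)methyl]cyclobutan-1-one (trans) | O=C1C[C@H](COCc2ccccc2)[C@H]1c1cc(OC)c(OCc2ccccc2)c(OC)c1 | intermediate
11 | 4-bromo-2,6-dimethoxyphenol | COc1cc(Br)cc(OC)c1O | starting material
12 | 2-(benzyloxy)-5-bromo-1,3-dimethoxybenzene | COc1cc(Br)cc(OC)c1OCc1ccccc1 | intermediate
13 | [4-(benzyloxy)-3,5-dimethoxyphenyl]lithium | [Li]c1cc(OC)c(OCc2ccccc2)c(OC)c1 | intermediate
14 | (1S,2S,3S)-1,2-bis[4-(benzyloxy)-3,5-dimethoxyphenyl]-3-[(benzyloxy)methyl]cyclobutan-1-ol (aryl groups trans; expected major isomer) | COc1cc([C@]2(O)C[C@H](COCc3ccccc3)[C@H]2c2cc(OC)c(OCc3ccccc3)c(OC)c2)cc(OC)c1OCc1ccccc1 | intermediate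
15 | (3S,4S)-6-(benzyloxy)-4-[4-(benzyloxy)-3,5-dimethoxyphenyl]-3-[(benzyloxy)methyl]-5,7-dimethoxy-3,4-dihydronaphthalen-1(2H)-one (trans) | COc1cc([C@H]2c3c(cc(OC)c(OCc4ccccc4)c3OC)C(=O)C[C@@H]2COCc2ccccc2)cc(OC)c1OCc1ccccc1 | intermediate
16 | (2Z,3R,4S)-6-(benzyloxy)-4-[4-(benzyloxy)-3,5-dimethoxyphenyl]-3-[(benzyloxy)methyl]-2-(hydroxymethylidene)-5,7-dimethoxy-3,4-dihydronaphthalen-1(2H)-one | COc1cc([C@H]2c3c(cc(OC)c(OCc4ccccc4)c3OC)C(=O)/C(=C\O)[C@@H]2COCc2ccccc2)cc(OC)c1OCc1ccccc1 | intermediate
17 | (2E,3R,4S)-6-(benzyloxy)-4-[4-(benzyloxy)-3,5-dimethoxyphenyl]-3-[(benzyloxy)methyl]-5,7-dimethoxy-2-[(propan-2-yloxy)methylidene]-3,4-dihydronaphthalen-1(2H)-one | COc1cc([C@H]2c3c(cc(OC)c(OCc4ccccc4)c3OC)C(=O)/C(=C/OC(C)C)[C@@H]2COCc2ccccc2)cc(OC)c1OCc1ccccc1 | intermediate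
18 | (2E,3R,4S)-6-(benzyloxy)-4-[4-(benzyloxy)-3,5-dimethoxyphenyl]-3-[(benzyloxy)methyl]-5,7-dimethoxy-2-[(propan-2-yloxy)methylidene]-1,2,3,4-tetrahydronaphthalen-1-ol (C1 epimers) | COc1cc([C@H]2c3c(cc(OC)c(OCc4ccccc4)c3OC)C(O)/C(=C/OC(C)C)[C@@H]2COCc2ccccc2)cc(OC)c1OCc1ccccc1 | intermediate
19 | (1S,2R)-7-(benzyloxy)-1-[4-(benzyloxy)-3,5-dimethoxyphenyl]-2-[(benzyloxy)methyl]-6,8-dimethoxy-1,2-dihydronaphthalene-3-carbaldehyde | COc1cc([C@H]2c3c(cc(OC)c(OCc4ccccc4)c3OC)C=C(C=O)[C@@H]2COCc2ccccc2)cc(OC)c1OCc1ccccc1 | intermediate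
20 | (1S,2R)-7-hydroxy-1-(4-hydroxy-3,5-dimethoxyphenyl)-2-(hydroxymethyl)-6,8-dimethoxy-1,2-dihydronaphthalene-3-carbaldehyde | COc1cc([C@H]2c3c(cc(OC)c(O)c3OC)C=C(C=O)[C@@H]2CO)cc(OC)c1O | target

**Step count**
Total: 10 steps. Longest linear sequence: 9 steps (1, 2, 3, 5, 6, 7, 8, 9, 10); step 4 is the side branch.

**Steps most likely to fail**

Step 6. The risks are further one-electron oxidation of the electron-rich product at its doubly benzylic C1–H, and loss of trans control if radical and cationic closures compete. The fallback sets out from 14 and separates bond cleavage from bond formation. A redox-neutral photoredox ring opening by proton-coupled electron transfer (iridium photocatalyst, collidine, catalytic thiophenol as hydrogen-atom donor, blue light) should cleave the same ring bond and give the open-chain ketone (3R)-1,4-bis[4-(benzyloxy)-3,5-dimethoxyphenyl]-3-[(benzyloxy)methyl]butan-1-one F1. One equivalent of DDQ in CH2Cl2/TFA at 0 °C would then abstract hydride from the 4-alkoxybenzylic CH2, and the cation should close onto the ortho carbon of the aryl ketone ring in a Friedel–Crafts sense. Cationic closures of this kind to 1-aryltetralins favour the trans isomer, so the sequence comes back to the route at 15.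

Step 3. The risks are insufficient facial discrimination by the auxiliary, erosion of C3 purity if cis and trans cycloadducts of opposite C3 sense converge on epimerisation at C2, and capture of the keteniminium ion by the electron-rich arene of a second molecule. The fallback sets out from bromide 12 and commercial, achiral 3-[(benzyloxy)methyl]cyclobutan-1-one. Deprotonation of one enantiotopic α-position with a chiral lithium amide (lithium bis(1-phenylethyl)amide of the appropriate hand, TMSCl present, THF, −100 °C) should give the silyl enol ether (S)-({3-[(benzyloxy)methyl]cyclobut-1-en-1-yl}oxy)trimethylsilane F2. Palladium-catalysed α-arylation of this enol ether with 12 (Pd(OAc)2, P(t-Bu)3, Bu3SnF, toluene, 80 °C) would then install the aryl group next to the fixed C3 centre, trans after equilibration, and the sequence comes back to the route at 10.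

Step 9. The risks are incomplete or conjugate hydride delivery to the cross-conjugated vinylogous ester, and capture of the highly stabilised C4 cation by the electron-rich rings of a second molecule during the acid phase. The fallback sets out from 15 and avoids the enol ether altogether. Sodium borohydride reduction should give the tetralol (3S,4S)-6-(benzyloxy)-4-[4-(benzyloxy)-3,5-dimethoxyphenyl]-3-[(benzyloxy)methyl]-5,7-dimethoxy-1,2,3,4-tetrahydronaphthalen-1-ol F3. Mild acid-catalysed dehydration (cat. TsOH, toluene, rt) would then give the styrene-type alkene (1S,2S)-7-(benzyloxy)-1-[4-(benzyloxy)-3,5-dimethoxyphenyl]-2-[(benzyloxy)methyl]-6,8-dimethoxy-1,2-dihydronaphthalene F4. Vilsmeier–Haack formylation (POCl3, DMF, 0 °C → rt, aqueous NaOAc work-up) should attack the β-carbon C3 of this para-alkoxystyrene and, after loss of the C3 proton and hydrolysis, come back to the route at 19.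

**Further compounds**
F1 | step 6 | (3R)-1,4-bis[4-(benzyloxy)-3,5-dimethoxyphenyl]-3-[(benzyloxy)methyl]butan-1-one | COc1cc(C(=O)C[C@H](COCc2ccccc2)Cc2cc(OC)c(OCc3ccccc3)c(OC)c2)cc(OC)c1OCc1ccccc1
F2 | step 3 | (S)-({3-[(benzyloxy)methyl]cyclobut-1-en-1-yl}oxy)trimethylsilane | C[Si](C)(C)OC1=C[C@@H](COCc2ccccc2)C1
F3 | step 9 | (3S,4S)-6-(benzyloxy)-4-[4-(benzyloxy)-3,5-dimethoxyphenyl]-3-[(benzyloxy)methyl]-5,7-dimethoxy-1,2,3,4-tetrahydronaphthalen-1-ol (C1 epimers) | COc1cc([C@H]2c3c(cc(OC)c(OCc4ccccc4)c3OC)C(O)C[C@@H]2COCc2ccccc2)cc(OC)c1OCc1ccccc1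
F4 | step 9 | (1S,2S)-7-(benzyloxy)-1-[4-(benzyloxy)-3,5-dimethoxyphenyl]-2-[(benzyloxy)methyl]-6,8-dimethoxy-1,2-dihydronaphthalene | COc1cc([C@H]2c3c(cc(OC)c(OCc4ccccc4)c3OC)C=C[C@@H]2COCc2ccccc2)cc(OC)c1OCc1ccccc1
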